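**Plan**
1. Cuts, in retrosynthetic order: the lactone C1–O bond and C2=C3 (lactonisation of a Z-enoate made by Ando olefination at C3); C12=C13 (cross-metathesis with 1-pentadecene, then saturation); the C11–O bond together with the O9/O11 acetal (allylic transposition); C9–C10 (allylation); C7–O with the O5/O7 acetal (same transposition); C5–C6 (allylation).
2. Enabling feature (lactone carbonyl = C1): carbinol C11 is 1,3-syn to carbinol C9 and is followed by C12–C13 of the saturated tail. Its oxygen can therefore arrive by a 1,3-shift from C13 across a C11=C12 alkene, while a six-membered 2-phenyl-1,3-dioxane through O9 and O11 locks the configuration and leaves a C12=C13 vinyl handle. C7 stands in the same relation to C5.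
3. Forward order: one linear chain grown from the C3 end (C3–C5, then to C9, C13 and C26). The O5/O7 dioxane forms first, the O9/O11 dioxane second, the dihydropyranone ring last.
4. Stereochemistry: C5 and C9 by reagent-controlled Brown allylation with one allylborane enantiomer; C7 and C11 relayed from them under thermodynamic control in the two Re2O7 steps; the C2=C3 Z geometry from the Ando phosphonate.

Key step: step 10

Remark: atoms are numbered along the target chain (lactone carbonyl = C1), and the allylborane is defined by its precursor (+)-Ipc2BOMe of the (−)-α-pinene series, which is taken to deliver allyl to the Re face of the aldehydes used here.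

In the names below, "benzylidene" always means the all-cis 2-phenyl-1,3-dioxane (phenyl and both chain substituents equatorial); the SMILES in the compound list define every centre.

**Step 1**
Reactants: 1 propane-1,3-diol
Product: 2 3-(tert-butyldiphenylsilyloxy)propan-1-ol
Conditions: NaH (1.0 equiv), THF, 0 °C to rt; then TBDPSCl (1.0 equiv), rt
Reagents that add atoms: tert-butyl(chloro)diphenylsilane, CC(C)(C)[Si](Cl)(c1ccccc1)c1ccccc1
Why: One equivalent of NaH turns the symmetrical diol into its poorly soluble monoalkoxide, which is O-silylated once (Williamson-type monosilylation of a symmetrical diol), so the mono-ether should predominate over the bis-ether.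

**Step 2**
Reactants: 2 3-(tert-butyldiphenylsilyloxy)propan-1-ol
Product: 3 3-(tert-butyldiphenylsilyloxy)propanal
Conditions: TEMPO (10 mol%), PhI(OAc)2 (1.1 equiv), CH2Cl2, rt
Reagents that add atoms: none
Why: The oxoammonium-mediated TEMPO/PhI(OAc)2 oxidation takes a primary alcohol to the aldehyde without over-oxidation, leaves the silyl ether alone and avoids the basic medium in which this β-silyloxy aldehyde would eliminate.

**Step 3**
Reactants: 3 3-(tert-butyldiphenylsilyloxy)propanal
Product: 5 (R)-1-(tert-butyldiphenylsilyloxy)hex-5-en-3-ol, via diisopinocampheylborinate ester 4 (not isolated)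
Conditions: (+)-Ipc2BOMe, allylMgBr, Et2O, −78 °C to rt; then 3, −78 °C; then NaOH, H2O2, 0 °C to rt
Reagents that add atoms: allylmagnesium bromide, C=CC[Mg]Br
Why: Brown allylation, in which the allylborane of the (−)-α-pinene series reacts through a closed six-membered chair transition state on the Re face of the aldehyde, so that C5 is set under reagent control as the (R)-carbinol (the future S centre of the lactone) before alkaline peroxide cleaves the borinate.

**Step 4**
Reactants: 5 (R)-1-(tert-butyldiphenylsilyloxy)hex-5-en-3-ol; 6 (Z)-but-2-ene-1,4-diol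
Product: 7 (2E,5R)-7-(tert-butyldiphenylsilyloxy)hept-2-ene-1,5-diol
Conditions: second-generation Grubbs catalyst RuCl2(=CHPh)(PCy3)(SIMes) (5 mol%), 6 (4 equiv), CH2Cl2, 40 °C
Reagents that add atoms: none
Why: Olefin cross-metathesis between the terminal alkene and the symmetrical internal diol installs the CH=CH–CH2OH unit with the usual E preference, free hydroxyls being tolerated by the ruthenium carbene and the alkene geometry being of no consequence for the next step.

**Step 5**
Reactants: 7 (2E,5R)-7-(tert-butyldiphenylsilyloxy)hept-2-ene-1,5-diol; 8 benzaldehyde dimethyl acetal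
Product: 10 (2S,4S,6S)-4-[2-(tert-butyldiphenylsilyloxy)ethyl]-2-phenyl-6-vinyl-1,3-dioxane, via transposed 5,7-syn-diol 9 (not isolated)
Conditions: Re2O7 (5 mol%), 8 (3 equiv), CH2Cl2, 0 °C to rt
Reagents that add atoms: none
Why: Rhenium-oxo-catalysed 1,3-transposition of the allylic alcohol (perrhenate ester, reversible [3,3] shift) is coupled with acid-catalysed acetal exchange, and since only the C7 epimer syn to the C5 hydroxyl can close the triequatorial 2-phenyl-1,3-dioxane, C7 and the acetal carbon are set from C5 under thermodynamic control.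

**Step 6**
Reactants: 10 (2S,4S,6S)-4-[2-(tert-butyldiphenylsilyloxy)ethyl]-2-phenyl-6-vinyl-1,3-dioxane
Product: 12 2-[cis,cis-6-[2-(tert-butyldiphenylsilyloxy)ethyl]-2-phenyl-1,3-dioxan-4-yl]ethan-1-ol, via B-alkyl-9-BBN adduct 11 (not isolated)
Conditions: 9-BBN, THF, 0 °C to rt; then NaOH, H2O2, H2O, 0 °C to rt
Reagents that add atoms: hydrogen peroxide, OO
Why: Hydroboration–oxidation with the bulky 9-BBN places boron on the terminal carbon of the monosubstituted alkene (anti-Markovnikov) and oxidation then gives the primary C9 alcohol, the acetal and the silyl ether being inert.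

**Step 7**
Reactants: 12 2-[cis,cis-6-[2-(tert-butyldiphenylsilyloxy)ethyl]-2-phenyl-1,3-dioxan-4-yl]ethan-1-ol
Product: 13 2-[cis,cis-6-[2-(tert-butyldiphenylsilyloxy)ethyl]-2-phenyl-1,3-dioxan-4-yl]acetaldehyde
Conditions: TEMPO (10 mol%), PhI(OAc)2 (1.1 equiv), CH2Cl2, rt
Reagents that add atoms: none
Why: The same TEMPO/PhI(OAc)2 oxidation stops at the aldehyde and is mild enough for the benzylidene acetal and for a β-alkoxy aldehyde that a base would cause to eliminate.

**Step 8**
Reactants: 13 2-[cis,cis-6-[2-(tert-butyldiphenylsilyloxy)ethyl]-2-phenyl-1,3-dioxan-4-yl]acetaldehyde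
Product: 15 (2R)-1-[cis,cis-6-[2-(tert-butyldiphenylsilyloxy)ethyl]-2-phenyl-1,3-dioxan-4-yl]pent-4-en-2-ol, via diisopinocampheylborinate ester 14 (not isolated)
Conditions: (+)-Ipc2BOMe, allylMgBr, Et2O, −78 °C to rt; then 13, −78 °C; then NaOH, H2O2, 0 °C to rt
Reagents that add atoms: allylmagnesium bromide, C=CC[Mg]Br
Why: A second Brown allylation with the same allylborane enantiomer adds to the Re face through the chair transition state and should give the (9R)-carbinol, 1,3-syn to O7, reagent control dominating the weak intrinsic bias of the β-alkoxy aldehyde.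

**Step 9**
Reactants: 15 (2R)-1-[cis,cis-6-[2-(tert-butyldiphenylsilyloxy)ethyl]-2-phenyl-1,3-dioxan-4-yl]pent-4-en-2-ol; 6 (Z)-but-2-ene-1,4-diol
Product: 16 (2E,5R)-6-[cis,cis-6-[2-(tert-butyldiphenylsilyloxy)ethyl]-2-phenyl-1,3-dioxan-4-yl]hex-2-ene-1,5-diol
Conditions: second-generation Grubbs catalyst RuCl2(=CHPh)(PCy3)(SIMes) (5 mol%), 6 (4 equiv), CH2Cl2, 40 °C
Reagents that add atoms: none
Why: Cross-metathesis as in step 4 converts the terminal alkene into the allylic alcohol (hydroxyl on C13, alkene C11=C12), with the secondary hydroxyl, the acetal and the silyl ether as spectators.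

**Step 10**
Reactants: 16 (2E,5R)-6-[cis,cis-6-[2-(tert-butyldiphenylsilyloxy)ethyl]-2-phenyl-1,3-dioxan-4-yl]hex-2-ene-1,5-diol; 8 benzaldehyde dimethyl acetal
Product: 18 all-syn 1-O-(tert-butyldiphenylsilyl)-3,5:7,9-di-O-benzylidene-undec-10-ene-1,3,5,7,9-pentol (target C3–C13; vinyl on C11), via transposed 9,11-syn-diol 17 (not isolated)
Conditions: Re2O7 (5 mol%), 8 (3 equiv), CH2Cl2, 0 °C to rt
Reagents that add atoms: none
Why: Re2O7 converts the primary allylic alcohol into a perrhenate ester that undergoes reversible [3,3]-sigmatropic 1,3-shifts, so the C13 alcohol, both C11 epimers of the secondary allylic alcohol and the alkene isomers interconvert. The closest known reaction type is the rhenium-oxo-catalysed allylic alcohol transposition run with in situ benzylidene acetalisation, already used in step 5. The 1,3-dioxane closes by acid-catalysed acetal exchange with 8: one hydroxyl forms a mixed acetal, loss of methanol gives an O-benzylic oxocarbenium ion, and the second hydroxyl adds to it in a 6-endo-trig closure. Both new stereocentres, C11 and the acetal carbon, are controlled by the C9 stereocentre, because only the 9,11-syn diol 17 can form a chair dioxane with the C8 chain, the vinyl group and phenyl all equatorial, and every event leading to it is reversible. The selectivities needed are regiochemical (oxygen on C11, not back on C13) and diastereochemical at C11, and both are secured by this acetal sink, which drains the syn secondary alcohol from an equilibrium that otherwise favours the primary isomer. The O5/O7 acetal is of the same kind and can at most exchange degenerately with 8, and the TBDPS ether is stable to the weakly acidic medium.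

**Step 11**
Reactants: 18 all-syn 1-O-(tert-butyldiphenylsilyl)-3,5:7,9-di-O-benzylidene-undec-10-ene-1,3,5,7,9-pentol; 19 1-pentadecene
Product: 20 all-syn (10E)-1-O-(tert-butyldiphenylsilyl)-3,5:7,9-di-O-benzylidene-tetracos-10-ene-1,3,5,7,9-pentol (target C3–C26)
Conditions: second-generation Grubbs catalyst RuCl2(=CHPh)(PCy3)(SIMes) (5–10 mol%), 19 (4 equiv), CH2Cl2, 40 °C
Reagents that add atoms: none
Why: Cross-metathesis of the vinyl group with an excess of the simple terminal alkene should favour the cross product because the oxygen-substituted vinyl partner is slow to homodimerise, ethene is lost, and the E/Z outcome is irrelevant since the alkene is reduced next.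

**Step 12**
Reactants: 20 all-syn (10E)-1-O-(tert-butyldiphenylsilyl)-3,5:7,9-di-O-benzylidene-tetracos-10-ene-1,3,5,7,9-pentol
Product: 21 all-syn 1-O-(tert-butyldiphenylsilyl)-3,5:7,9-di-O-benzylidene-tetracosane-1,3,5,7,9-pentol
Conditions: TsNHNH2, NaOAc, DME–H2O, 85 °C
Reagents that add atoms: none
Why: Diimide, released thermally from the sulfonyl hydrazide, transfers two hydrogens to the unpolarised disubstituted alkene in a concerted syn fashion (diimide reduction) and, unlike hydrogenation over palladium, cannot hydrogenolyse the benzylic acetals.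

**Step 13**
Reactants: 21 all-syn 1-O-(tert-butyldiphenylsilyl)-3,5:7,9-di-O-benzylidene-tetracosane-1,3,5,7,9-pentol
Product: 22 all-syn 3,5:7,9-di-O-benzylidene-tetracosane-1,3,5,7,9-pentol (free C3 alcohol)
Conditions: Bu4NF, THF, rt
Reagents that add atoms: none
Why: Fluoride-induced desilylation, driven by the strong Si–F bond, frees the primary alcohol while the base-stable acetals are untouched.

**Step 14**
Reactants: 22 all-syn 3,5:7,9-di-O-benzylidene-tetracosane-1,3,5,7,9-pentol
Product: 23 all-syn 3,5:7,9-di-O-benzylidene-3,5,7,9-tetrahydroxytetracosanal (C3 aldehyde)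
Conditions: TEMPO (10 mol%), PhI(OAc)2 (1.1 equiv), CH2Cl2, rt
Reagents that add atoms: none
Why: TEMPO/PhI(OAc)2 oxidation of the primary alcohol to the aldehyde, as in steps 2 and 7, with no epimerisable centre next to the new carbonyl.

**Step 15**
Reactants: 23 all-syn 3,5:7,9-di-O-benzylidene-3,5,7,9-tetrahydroxytetracosanal
Product: 24 ethyl (2Z)-5,7:9,11-di-O-benzylidene-5,7,9,11-tetrahydroxyhexacos-2-enoate (all-syn)
Conditions: (o-TolO)2P(O)CH2CO2Et, NaH, THF, −78 to 0 °C
Reagents that add atoms: ethyl 2-[bis(2-methylphenoxy)phosphoryl]acetate, CCOC(=O)CP(=O)(Oc1ccccc1C)Oc1ccccc1C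
Why: In the Ando variant of the Horner–Wadsworth–Emmons olefination the electron-poor diaryl phosphonate makes oxaphosphetane collapse faster than equilibration, so the kinetically formed (Z)-enoate is expected, and the low temperature also suppresses β-elimination of the aldehyde.

**Step 16**
Reactants: 24 ethyl (2Z)-5,7:9,11-di-O-benzylidene-5,7,9,11-tetrahydroxyhexacos-2-enoate
Product: 26 (6S)-6-[(2R,4R,6R)-2,4,6-trihydroxyhenicosyl]-5,6-dihydro-2H-pyran-2-one, via tetrahydroxy (Z)-enoate 25 (not isolated)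
Conditions: AcOH–H2O (4:1), 60 °C
Reagents that add atoms: none
Why: Aqueous acid hydrolyses both benzylidene acetals, and the C5 hydroxyl of the resulting tetraol ester then closes the six-membered ring onto the cis-disposed ester (acid-catalysed lactonisation, 6-exo-trig at the ester carbonyl) with loss of ethanol, no C–O bond at a stereocentre being broken so that C5, C7, C9 and C11 keep their configuration.

**Compound list**
1 | propane-1,3-diol | OCCCO | starting material
2 | 3-(tert-butyldiphenylsilyloxy)propan-1-ol | OCCCO[Si](c1ccccc1)(c1ccccc1)C(C)(C)C | intermediate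
3 | 3-(tert-butyldiphenylsilyloxy)propanal | O=CCCO[Si](c1ccccc1)(c1ccccc1)C(C)(C)C | intermediate
4 | diisopinocampheylborinate ester of 5 (Ipc2B on the C5 oxygen; not isolated) | C=CC[C@@H](OB([C@H]1C[C@H]2C[C@@H]([C@@H]1C)C2(C)C)[C@H]1C[C@H]2C[C@@H]([C@@H]1C)C2(C)C)CCO[Si](c1ccccc1)(c1ccccc1)C(C)(C)C | intermediate
5 | (R)-1-(tert-butyldiphenylsilyloxy)hex-5-en-3-ol (target C3–C8) | C=CC[C@@H](O)CCO[Si](c1ccccc1)(c1ccccc1)C(C)(C)C | intermediate
6 | (Z)-but-2-ene-1,4-diol | OC/C=C\CO | starting material
7 | (2E,5R)-7-(tert-butyldiphenylsilyloxy)hept-2-ene-1,5-diol (target C3–C9) | OC/C=C/C[C@@H](O)CCO[Si](c1ccccc1)(c1ccccc1)C(C)(C)C | intermediate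
8 | benzaldehyde dimethyl acetal | COC(OC)c1ccccc1 | starting material
9 | (3S,5S)-7-(tert-butyldiphenylsilyloxy)hept-1-ene-3,5-diol (5,7-syn diol, vinyl on C7; not isolated) | C=C[C@@H](O)C[C@@H](O)CCO[Si](c1ccccc1)(c1ccccc1)C(C)(C)C | intermediate
10 | (2S,4S,6S)-4-[2-(tert-butyldiphenylsilyloxy)ethyl]-2-phenyl-6-vinyl-1,3-dioxane (O5/O7 benzylidene, vinyl on C7) | C=C[C@@H]1C[C@H](CCO[Si](c2ccccc2)(c2ccccc2)C(C)(C)C)O[C@H](c2ccccc2)O1 | intermediate
11 | B-alkyl-9-borabicyclo[3.3.1]nonane from 10 (boron on C9; not isolated) | C1CC2CCCC(C1)B2CC[C@@H]1C[C@H](CCO[Si](c2ccccc2)(c2ccccc2)C(C)(C)C)O[C@H](c2ccccc2)O1 | intermediate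
12 | 2-[cis,cis-6-[2-(tert-butyldiphenylsilyloxy)ethyl]-2-phenyl-1,3-dioxan-4-yl]ethan-1-ol (C9 alcohol) | OCC[C@@H]1C[C@H](CCO[Si](c2ccccc2)(c2ccccc2)C(C)(C)C)O[C@H](c2ccccc2)O1 | intermediate
13 | 2-[cis,cis-6-[2-(tert-butyldiphenylsilyloxy)ethyl]-2-phenyl-1,3-dioxan-4-yl]acetaldehyde (C9 aldehyde) | O=CC[C@@H]1C[C@H](CCO[Si](c2ccccc2)(c2ccccc2)C(C)(C)C)O[C@H](c2ccccc2)O1 | intermediate
14 | diisopinocampheylborinate ester of 15 (Ipc2B on the C9 oxygen; not isolated) | C=CC[C@@H](OB([C@H]1C[C@H]2C[C@@H]([C@@H]1C)C2(C)C)[C@H]1C[C@H]2C[C@@H]([C@@H]1C)C2(C)C)C[C@@H]1C[C@H](CCO[Si](c2ccccc2)(c2ccccc2)C(C)(C)C)O[C@H](c2ccccc2)O1 | intermediate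
15 | (2R)-1-[cis,cis-6-[2-(tert-butyldiphenylsilyloxy)ethyl]-2-phenyl-1,3-dioxan-4-yl]pent-4-en-2-ol (9R carbinol, syn to O7; target C3–C12) | C=CC[C@@H](O)C[C@@H]1C[C@H](CCO[Si](c2ccccc2)(c2ccccc2)C(C)(C)C)O[C@H](c2ccccc2)O1 | intermediate
16 | (2E,5R)-6-[cis,cis-6-[2-(tert-butyldiphenylsilyloxy)ethyl]-2-phenyl-1,3-dioxan-4-yl]hex-2-ene-1,5-diol (free 9-OH and 13-OH, C11=C12; key-step precursor) | OC/C=C/C[C@@H](O)C[C@@H]1C[C@H](CCO[Si](c2ccccc2)(c2ccccc2)C(C)(C)C)O[C@H](c2ccccc2)O1 | intermediate
17 | 1-[cis,cis-6-[2-(tert-butyldiphenylsilyloxy)ethyl]-2-phenyl-1,3-dioxan-4-yl]hex-5-ene-2,4-diol (9,11-syn diol, vinyl on C11; not isolated) | C=C[C@@H](O)C[C@@H](O)C[C@@H]1C[C@H](CCO[Si](c2ccccc2)(c2ccccc2)C(C)(C)C)O[C@H](c2ccccc2)O1 | intermediate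
18 | all-syn 1-O-(tert-butyldiphenylsilyl)-3,5:7,9-di-O-benzylidene-undec-10-ene-1,3,5,7,9-pentol (O5/O7 and O9/O11 benzylidenes, vinyl on C11; key-step product) | C=C[C@@H]1C[C@H](C[C@@H]2C[C@H](CCO[Si](c3ccccc3)(c3ccccc3)C(C)(C)C)O[C@H](c3ccccc3)O2)O[C@H](c3ccccc3)O1 | intermediate
19 | 1-pentadecene | C=CCCCCCCCCCCCCC | starting material
20 | all-syn (10E)-1-O-(tert-butyldiphenylsilyl)-3,5:7,9-di-O-benzylidene-tetracos-10-ene-1,3,5,7,9-pentol (target C3–C26, C12=C13) | CCCCCCCCCCCCC/C=C/[C@@H]1C[C@H](C[C@@H]2C[C@H](CCO[Si](c3ccccc3)(c3ccccc3)C(C)(C)C)O[C@H](c3ccccc3)O2)O[C@H](c3ccccc3)O1 | intermediate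
21 | all-syn 1-O-(tert-butyldiphenylsilyl)-3,5:7,9-di-O-benzylidene-tetracosane-1,3,5,7,9-pentol | CCCCCCCCCCCCCCC[C@@H]1C[C@H](C[C@@H]2C[C@H](CCO[Si](c3ccccc3)(c3ccccc3)C(C)(C)C)O[C@H](c3ccccc3)O2)O[C@H](c3ccccc3)O1 | intermediate
22 | all-syn 3,5:7,9-di-O-benzylidene-tetracosane-1,3,5,7,9-pentol (free C3 alcohol) | CCCCCCCCCCCCCCC[C@@H]1C[C@H](C[C@@H]2C[C@H](CCO)O[C@H](c3ccccc3)O2)O[C@H](c3ccccc3)O1 | intermediate
23 | all-syn 3,5:7,9-di-O-benzylidene-3,5,7,9-tetrahydroxytetracosanal (C3 aldehyde) | CCCCCCCCCCCCCCC[C@@H]1C[C@H](C[C@@H]2C[C@H](CC=O)O[C@H](c3ccccc3)O2)O[C@H](c3ccccc3)O1 | intermediate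
24 | ethyl (2Z)-5,7:9,11-di-O-benzylidene-5,7,9,11-tetrahydroxyhexacos-2-enoate (all-syn) | CCCCCCCCCCCCCCC[C@@H]1C[C@H](C[C@@H]2C[C@H](C/C=C\C(=O)OCC)O[C@H](c3ccccc3)O2)O[C@H](c3ccccc3)O1 | intermediate
25 | ethyl (2Z)-5,7,9,11-tetrahydroxyhexacos-2-enoate (all-syn, configuration as in 26; not isolated) | CCCCCCCCCCCCCCC[C@@H](O)C[C@@H](O)C[C@@H](O)C[C@@H](O)C/C=C\C(=O)OCC | intermediate
26 | (6S)-6-[(2R,4R,6R)-2,4,6-trihydroxyhenicosyl]-5,6-dihydro-2H-pyran-2-one (CNP0231118.1; 5S,7R,9R,11R in chain numbering) | CCCCCCCCCCCCCCC[C@@H](O)C[C@@H](O)C[C@@H](O)C[C@@H]1CC=CC(=O)O1 | target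

**Count**
Total: 16 steps. Longest linear sequence: 16 steps, from propane-1,3-diol (1) to 26; the route is fully linear.

**Steps most likely to fail, with fallbacks**

Step 10. The perrhenate ester may ionise to an allyl cation and be lost by elimination or internal etherification, and acid-mediated migration or loss of the existing acetal may prevent clean funnelling into the single syn acetal. The fallback sets out from 15 and comes back to the route at 21, making the same O9/O11 ring and C11–O bond by a thermodynamic benzylidene trap but with an enoate as the activating group. Cross-metathesis of 15 with ethyl acrylate (second-generation Grubbs catalyst RuCl2(=CHPh)(PCy3)(SIMes), CH2Cl2, 40 °C) should give the ethyl (E)-δ-hydroxy enoate F1. Benzaldehyde with catalytic KOtBu in THF at 0 °C (hemiacetal alkoxide, then reversible intramolecular oxa-Michael addition, syn-selective for the triequatorial dioxane) should give the bis(benzylidene) ester F2. Reduction with iBu2AlH in CH2Cl2 at −78 °C gives the C13 aldehyde F3. A Wittig reaction with the ylide from tridecyltriphenylphosphonium bromide and NaN(SiMe3)2 in THF gives the C13=C14 (Z)-alkene F4. Diimide reduction under the conditions of step 12 then gives 21.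

Step 11. Metathesis at the hindered, oxygen-substituted vinyl group may be sluggish while the partner alkene homodimerises and the catalyst decays, and double-bond migration by ruthenium hydrides may shorten the chain. The fallback sets out from 18 and comes back at 21. Johnson–Lemieux cleavage of the vinyl group (catalytic OsO4, NaIO4, 2,6-lutidine, dioxane–H2O; ozone is avoided because it attacks the acetal C–H of benzylidene acetals) gives the C12 aldehyde F5, whose C11 substituent is equatorial and therefore not prone to epimerise. A Wittig reaction with the ylide from tetradecyltriphenylphosphonium bromide and NaN(SiMe3)2 gives the (Z)-alkene F6. The diimide reduction of step 12 converges on 21.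

Step 16. Hydrolysis of the second benzylidene may be incomplete under conditions mild enough for the product, and forcing it may cause conjugate addition of the C7 hydroxyl into the unsaturated lactone or Z-to-E isomerisation before ring closure. The fallback sets out from 21 and comes back at 26 by exchanging the acetals before the enoate exists. Hydrogenolysis (H2, Pd(OH)2/C, EtOAc–MeOH) gives the tetraol silyl ether F7. 2,2-Dimethoxypropane with PPTS gives the bis(acetonide) F8, the only way to place all four syn hydroxyls in two six-membered acetals. Bu4NF gives the alcohol F9, TEMPO/PhI(OAc)2 gives the aldehyde F10, and the Ando olefination of step 15 gives the (Z)-enoate F11. The much more labile acetonides are then removed with PPTS in MeOH at rt, and the tetraol ester 25 lactonises to 26.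

**Further compounds**
F1 | step 10 | ethyl (2E,5R)-6-[cis,cis-6-[2-(tert-butyldiphenylsilyloxy)ethyl]-2-phenyl-1,3-dioxan-4-yl]-5-hydroxyhex-2-enoate | CCOC(=O)/C=C/C[C@@H](O)C[C@@H]1C[C@H](CCO[Si](c2ccccc2)(c2ccccc2)C(C)(C)C)O[C@H](c2ccccc2)O1
F2 | step 10 | all-syn O5/O7, O9/O11 bis(benzylidene) ethyl ester with CH2CO2Et on C11 (target C3–C13) | CCOC(=O)C[C@@H]1C[C@H](C[C@@H]2C[C@H](CCO[Si](c3ccccc3)(c3ccccc3)C(C)(C)C)O[C@H](c3ccccc3)O2)O[C@H](c3ccccc3)O1
F3 | step 10 | all-syn bis(benzylidene) C13 aldehyde (CH2CHO on C11) | O=CC[C@@H]1C[C@H](C[C@@H]2C[C@H](CCO[Si](c3ccccc3)(c3ccccc3)C(C)(C)C)O[C@H](c3ccccc3)O2)O[C@H](c3ccccc3)O1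
F4 | step 10 | all-syn bis(benzylidene) (Z)-C13=C14 alkene (target C3–C26) | CCCCCCCCCCCC/C=C\C[C@@H]1C[C@H](C[C@@H]2C[C@H](CCO[Si](c3ccccc3)(c3ccccc3)C(C)(C)C)O[C@H](c3ccccc3)O2)O[C@H](c3ccccc3)O1
F5 | step 11 | all-syn bis(benzylidene) C12 aldehyde (CHO on C11) | O=C[C@@H]1C[C@H](C[C@@H]2C[C@H](CCO[Si](c3ccccc3)(c3ccccc3)C(C)(C)C)O[C@H](c3ccccc3)O2)O[C@H](c3ccccc3)O1
F6 | step 11 | all-syn bis(benzylidene) (Z)-C12=C13 alkene (Z isomer of 20) | CCCCCCCCCCCCC/C=C\[C@@H]1C[C@H](C[C@@H]2C[C@H](CCO[Si](c3ccccc3)(c3ccccc3)C(C)(C)C)O[C@H](c3ccccc3)O2)O[C@H](c3ccccc3)O1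
F7 | step 16 | all-syn 1-O-(tert-butyldiphenylsilyl)tetracosane-1,3,5,7,9-pentol (free 5,7,9,11-tetraol) | CCCCCCCCCCCCCCC[C@@H](O)C[C@@H](O)C[C@@H](O)C[C@@H](O)CCO[Si](c1ccccc1)(c1ccccc1)C(C)(C)C
F8 | step 16 | all-syn 1-O-(tert-butyldiphenylsilyl)-3,5:7,9-di-O-isopropylidene-tetracosane-1,3,5,7,9-pentol | CCCCCCCCCCCCCCC[C@@H]1C[C@H](C[C@@H]2C[C@H](CCO[Si](c3ccccc3)(c3ccccc3)C(C)(C)C)OC(C)(C)O2)OC(C)(C)O1
F9 | step 16 | all-syn 3,5:7,9-di-O-isopropylidene-tetracosane-1,3,5,7,9-pentol (free C3 alcohol) | CCCCCCCCCCCCCCC[C@@H]1C[C@H](C[C@@H]2C[C@H](CCO)OC(C)(C)O2)OC(C)(C)O1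
F10 | step 16 | all-syn 3,5:7,9-di-O-isopropylidene-3,5,7,9-tetrahydroxytetracosanal | CCCCCCCCCCCCCCC[C@@H]1C[C@H](C[C@@H]2C[C@H](CC=O)OC(C)(C)O2)OC(C)(C)O1
F11 | step 16 | ethyl (2Z)-5,7:9,11-di-O-isopropylidene-5,7,9,11-tetrahydroxyhexacos-2-enoate (all-syn) | CCCCCCCCCCCCCCC[C@@H]1C[C@H](C[C@@H]2C[C@H](C/C=C\C(=O)OCC)OC(C)(C)O2)OC(C)(C)O1
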